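**Retrosynthetic overview**
1. Endgame: global desilylation ← Corey–Bakshi–Shibata reduction of the ring-A enone ← Dess–Martin oxidation of the carbinol delivered by the key step.
2. Key disconnection: the bond between the chain-bearing alkene carbon of ring A and the first side-chain CH2, formed while ring A itself closes. A zerovalent-palladium, anti-Wacker-type alkylative cyclization joins acyclic 4,4-dimethylhept-5-ynal with the B-alkyl-9-BBN made from the side-chain diene (6-endo-dig, net trans addition across the alkyne).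
3. Enabling feature: ring A is a 2-methylcyclohex-2-en-1-ol in which the carbinol carbon, the methyl-bearing alkene carbon, the chain-bearing alkene carbon and the gem-dimethyl carbon are contiguous. These map onto the aldehyde carbon, the two carbons of a methyl-capped alkyne and a quaternary propargylic carbon of a 5-alkynal.
4. Side-chain fragment: butenolide by Bestmann-ylide closure of an (S)-α-hydroxy ketone, itself from SAMP-hydrazone alkylation of 2,2-dimethyl-1,3-dioxan-5-one with a (2Z)-allylic bromide. The bromide comes from syn-carbocupration of a 4-silyloxybut-2-ynoate, cross-metathesis with methacrolein and Wittig methylenation.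
5. Ring order: butenolide ring first (step 16), ring A last (step 17); the alkynal is made from 2,2-dimethylpent-4-enal in four steps.

Key step: step 17

Remark: the ring-A carbinol is not expected to be controlled in the key step and is therefore set afterwards at the enone stage (steps 18 and 19); TBDPS = tert-butyldiphenylsilyl.

**Route**

Step 1
Reactants: 1 2,2-dimethylpent-4-enal
Product: 2 1,1-dibromo-3,3-dimethylhexa-1,5-diene
Conditions: CBr4, PPh3, Zn, CH2Cl2, rt; then 1
Reagents that add atoms: tetrabromomethane, BrC(Br)(Br)Br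
Why: Corey–Fuchs dibromo-olefination (Wittig reaction of the dibromomethylene ylide) should run cleanly on this non-enolisable aldehyde.

Step 2
Reactants: 2 1,1-dibromo-3,3-dimethylhexa-1,5-diene
Product: 4 4,4-dimethylhept-1-en-5-yne, via lithium acetylide 3 (not isolated)
Conditions: n-BuLi (2.1 equiv), THF, −78 → 0 °C; then MeI, 0 °C → rt
Reagents that add atoms: iodomethane, CI
Why: the second stage of the Corey–Fuchs alkyne synthesis (lithium–bromine exchange and Fritsch–Buttenberg–Wiechell rearrangement) gives the lithium acetylide, which should be C-methylated in the same flask.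

Step 3
Reactants: 4 4,4-dimethylhept-1-en-5-yne
Product: 6 4,4-dimethylhept-5-yn-1-ol, via alkylborane 5 (not isolated)
Conditions: 9-BBN, THF, 0 °C → rt; then NaOH, H2O2, 0 °C
Reagents that add atoms: hydrogen peroxide, OO
Why: anti-Markovnikov hydroboration–oxidation, in which 9-BBN should select the terminal alkene over the internal alkyne shielded by the quaternary carbon.

Step 4
Reactants: 6 4,4-dimethylhept-5-yn-1-ol
Product: 7 4,4-dimethylhept-5-ynal
Conditions: Dess–Martin periodinane, NaHCO3, CH2Cl2, 0 °C → rt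
Reagents that add atoms: none
Why: Dess–Martin oxidation should stop at the aldehyde and leave the alkyne untouched.

Step 5
Reactants: 8 tert-butyldiphenyl(prop-2-yn-1-yloxy)silane
Product: 10 methyl 4-(TBDPS-oxy)but-2-ynoate, via lithium acetylide 9 (not isolated)
Conditions: n-BuLi, THF, −78 °C; then ClCO2Me, −78 → 0 °C
Reagents that add atoms: methyl chloroformate, COC(=O)Cl
Why: C-acylation of a lithium acetylide with a chloroformate is a standard ynoate synthesis.

Step 6
Reactants: 10 methyl 4-(TBDPS-oxy)but-2-ynoate; 11 but-3-en-1-ylmagnesium bromide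
Product: 12 methyl (2Z)-3-[(TBDPS-oxy)methyl]hepta-2,6-dienoate
Conditions: 11 (2.2 equiv), CuBr·SMe2 (1.1 equiv), THF, −78 °C; then 10, −78 °C; MeOH quench at −78 °C
Reagents that add atoms: none
Why: syn-carbocupration (conjugate addition of a magnesium dialkylcuprate) of the ynoate followed by protonation with retention at −78 °C should place the ester cis to the silyloxymethyl group, which sets the (2Z) alkene.

Step 7
Reactants: 12 methyl (2Z)-3-[(TBDPS-oxy)methyl]hepta-2,6-dienoate; 13 methacrolein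
Product: 14 methyl (2Z,6E)-3-[(TBDPS-oxy)methyl]-7-methyl-8-oxoocta-2,6-dienoate
Conditions: 13 (5 equiv), second-generation Grubbs catalyst (5 mol%), CH2Cl2, 40 °C
Reagents that add atoms: none
Why: olefin cross-metathesis of the terminal alkene with methacrolein should give the (E)-2-methyl enal under thermodynamic control (formyl trans to the chain), while the electron-poor trisubstituted enoate stays inert.

Step 8
Reactants: 14 methyl (2Z,6E)-3-[(TBDPS-oxy)methyl]-7-methyl-8-oxoocta-2,6-dienoate
Product: 15 methyl (2Z,6E)-3-[(TBDPS-oxy)methyl]-7-methylnona-2,6,8-trienoate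
Conditions: Ph3PCH3Br, KOt-Bu, THF, 0 °C; then 14, −78 → 0 °C
Reagents that add atoms: methyltriphenylphosphonium bromide, C[P+](c1ccccc1)(c1ccccc1)c1ccccc1.[Br-]
Why: Wittig methylenation of the aldehyde should leave the ester and both alkene geometries unchanged.

Step 9
Reactants: 15 methyl (2Z,6E)-3-[(TBDPS-oxy)methyl]-7-methylnona-2,6,8-trienoate
Product: 16 (2Z,6E)-3-[(TBDPS-oxy)methyl]-7-methylnona-2,6,8-trien-1-ol
Conditions: i-Bu2AlH (2.5 equiv), CH2Cl2, −78 °C
Reagents that add atoms: none
Why: 1,2-reduction of the enoate with i-Bu2AlH should give the allylic alcohol with retention of geometry, and the bulky TBDPS group resists silyl migration.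

Step 10
Reactants: 16 (2Z,6E)-3-[(TBDPS-oxy)methyl]-7-methylnona-2,6,8-trien-1-ol
Product: 17 (2Z,6E)-1-bromo-3-[(TBDPS-oxy)methyl]-7-methylnona-2,6,8-triene
Conditions: CBr4, PPh3, CH2Cl2, −20 °C
Reagents that add atoms: tetrabromomethane, BrC(Br)(Br)Br
Why: Appel bromination of a primary allylic alcohol under neutral conditions should give the primary bromide without allylic transposition.

Step 11
Reactants: 18 2,2-dimethyl-1,3-dioxan-5-one; 19 SAMP, (S)-1-amino-2-(methoxymethyl)pyrrolidine
Product: 20 SAMP hydrazone of 2,2-dimethyl-1,3-dioxan-5-one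
Conditions: cyclohexane, reflux, Dean–Stark
Reagents that add atoms: none
Why: hydrazone condensation with azeotropic removal of water.

Step 12
Reactants: 20 SAMP hydrazone of 2,2-dimethyl-1,3-dioxan-5-one; 17 (2Z,6E)-1-bromo-3-[(TBDPS-oxy)methyl]-7-methylnona-2,6,8-triene
Product: 22 SAMP hydrazone of (4S)-4-[(2Z,6E)-3-[(TBDPS-oxy)methyl]-7-methylnona-2,6,8-trien-1-yl]-2,2-dimethyl-1,3-dioxan-5-one, via lithium azaenolate 21 (not isolated)
Conditions: t-BuLi (1.05 equiv), THF, −78 °C; then 17, −100 → −78 °C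
Reagents that add atoms: none
Why: Enders SAMP-hydrazone alkylation, in which the chelated lithium azaenolate is alkylated by the allylic bromide (SN2) on the face left open by the methoxymethylpyrrolidine auxiliary, should set the (S) centre that becomes C5 of the butenolide.

Step 13
Reactants: 22 SAMP hydrazone of the (4S)-alkylated dioxanone
Product: 23 (4S)-4-[(2Z,6E)-3-[(TBDPS-oxy)methyl]-7-methylnona-2,6,8-trien-1-yl]-2,2-dimethyl-1,3-dioxan-5-one
Conditions: sat. aq. oxalic acid, Et2O, rt
Reagents that add atoms: water, O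
Why: mild two-phase acidic hydrazone hydrolysis should free the ketone without epimerising the α-centre or cleaving the acetonide, and it returns the auxiliary.

Step 14
Reactants: 23 (4S)-alkylated 2,2-dimethyl-1,3-dioxan-5-one
Product: 24 (3S,5Z,9E)-1,3-dihydroxy-6-[(TBDPS-oxy)methyl]-10-methyldodeca-5,9,11-trien-2-one
Conditions: AcOH/THF/H2O (3:1:1), rt
Reagents that add atoms: none
Why: acid-catalysed acetal hydrolysis under conditions that the primary TBDPS ether and the diene should survive.

Step 15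
Reactants: 24 (3S,5Z,9E)-1,3-dihydroxy-6-[(TBDPS-oxy)methyl]-10-methyldodeca-5,9,11-trien-2-one
Product: 25 (3S,5Z,9E)-3-hydroxy-1-(TBDPS-oxy)-6-[(TBDPS-oxy)methyl]-10-methyldodeca-5,9,11-trien-2-one
Conditions: t-BuPh2SiCl (1.05 equiv), imidazole, CH2Cl2, −20 → 0 °C
Reagents that add atoms: tert-butyl(chloro)diphenylsilane, CC(C)(C)[Si](Cl)(c1ccccc1)c1ccccc1
Why: silylation with the bulky chlorosilane should select the primary over the secondary hydroxyl group.

Step 16
Reactants: 25 (3S,5Z,9E)-3-hydroxy-1-(TBDPS-oxy)-6-[(TBDPS-oxy)methyl]-10-methyldodeca-5,9,11-trien-2-one; 26 (triphenylphosphoranylidene)ketene (Bestmann ylide)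
Product: 28 (5S)-4-[(TBDPS-oxy)methyl]-5-[(2Z,6E)-3-[(TBDPS-oxy)methyl]-7-methylnona-2,6,8-trien-1-yl]furan-2(5H)-one, via ylide ester 27 (not isolated)
Conditions: 26 (1.2 equiv), toluene, 80 °C
Reagents that add atoms: none
Why: Bestmann-ylide butenolide synthesis, in which the secondary alcohol adds to the ketene ylide and the resulting ester ylide closes onto the ketone by intramolecular Wittig reaction under neutral conditions, should carry the carbinol centre unchanged into C5 of the butenolide.

Step 17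
Reactants: 28 (5S)-4-[(TBDPS-oxy)methyl]-5-[(2Z,6E)-3-[(TBDPS-oxy)methyl]-7-methylnona-2,6,8-trien-1-yl]furan-2(5H)-one; 7 4,4-dimethylhept-5-ynal
Product: 30 (5S)-4-[(TBDPS-oxy)methyl]-5-[(2Z,6E)-9-(3-hydroxy-2,6,6-trimethylcyclohex-1-en-1-yl)-3-[(TBDPS-oxy)methyl]-7-methylnona-2,6-dien-1-yl]furan-2(5H)-one as a mixture of both epimers at the ring-A carbinol, via B-alkyl-9-BBN 29 (not isolated)
Conditions: 9-BBN (1.05 equiv), THF, 0 °C → rt; then MeOH, 7 (1.3 equiv), Pd(PPh3)4 (5 mol%), 65 °C
Reagents that add atoms: none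
Why: Proposed new method: hydroboration of the monosubstituted vinyl group of 28 gives the primary B-alkyl-9-BBN 29; zerovalent palladium then binds the alkyne of 7, the methyl-bearing alkyne carbon attacks the methanol-activated aldehyde anti to the metal (anti-Wacker-type oxidative addition) to close ring A and leave a divalent alkenylpalladium alkoxide on the carbon next to the gem-dimethyl group, and this species takes the alkyl group from boron (alkoxide-assisted transmetalation, no external base) and reductively eliminates to form the ring-A C(sp2)–CH2 bond. The closest known reaction types are the anti-Wacker-type alkylative cyclization of 5-alkynals with aryl- and alkenylboron reagents under zerovalent palladium in methanol and the B-alkyl Suzuki–Miyaura coupling of 2,6,6-trimethylcyclohexenyl triflates, which passes through the same kind of hindered alkenylpalladium intermediate; new here is the transfer of a primary alkyl group from a 9-BBN reagent inside the cyclization manifold. Ring A closes in the 6-endo-dig mode with net trans addition of the aldehyde carbon and the alkyl group across the alkyne, which is the endocyclic tetrasubstituted alkene of the target. The one new stereocentre, the ring-A carbinol, is formed without an element of control, so both epimers are expected and the centre is reset in steps 18 and 19. The step needs 6-endo over 5-exo closure, secured by the quaternary propargylic carbon (a 5-exo product would carry a tetrasubstituted exocyclic alkene pressed against the gem-dimethyl group), and chemoselective hydroboration, secured by the preference of 9-BBN for the only monosubstituted alkene of 28. The base-free medium should leave the base-labile C5–H of the butenolide untouched.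

Step 18
Reactants: 30 ring-A carbinol (both epimers)
Product: 31 (5S)-4-[(TBDPS-oxy)methyl]-5-[(2Z,6E)-3-[(TBDPS-oxy)methyl]-7-methyl-9-(2,6,6-trimethyl-3-oxocyclohex-1-en-1-yl)nona-2,6-dien-1-yl]furan-2(5H)-one
Conditions: Dess–Martin periodinane, NaHCO3, CH2Cl2, 0 °C → rt
Reagents that add atoms: none
Why: Dess–Martin oxidation should converge both carbinol epimers on the single enone, with silyl ethers, trisubstituted alkenes and butenolide inert.

Step 19
Reactants: 31 ring-A enone
Product: 32 (5S)-4-[(TBDPS-oxy)methyl]-5-[(2Z,6E)-9-[(3S)-3-hydroxy-2,6,6-trimethylcyclohex-1-en-1-yl]-3-[(TBDPS-oxy)methyl]-7-methylnona-2,6-dien-1-yl]furan-2(5H)-one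
Conditions: (R)-2-methyl-CBS-oxazaborolidine (0.5 equiv), catecholborane (2 equiv), toluene, −78 °C
Reagents that add atoms: none
Why: Corey–Bakshi–Shibata reduction, in which the (R)-oxazaborolidine treats the methyl-substituted alkene as the large group and the ring CH2 as the small group, should deliver hydride to the face that gives the (S)-carbinol of ring A, while the butenolide is not reduced at this temperature.

Step 20
Reactants: 32 bis-TBDPS ether of the target
Product: 33 (5S)-4-(hydroxymethyl)-5-[(2Z,6E)-3-(hydroxymethyl)-9-[(3S)-3-hydroxy-2,6,6-trimethylcyclohex-1-en-1-yl]-7-methylnona-2,6-dien-1-yl]furan-2(5H)-one (CNP0330392.1)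
Conditions: HF·pyridine, pyridine, THF, 0 °C → rt
Reagents that add atoms: none
Why: fluoride-mediated desilylation of both primary TBDPS ethers under buffered, non-basic conditions should spare the butenolide C5–H and the allylic alcohol.

**Compound list**
1 | 2,2-dimethylpent-4-enal | C=CCC(C)(C)C=O | starting material
2 | 1,1-dibromo-3,3-dimethylhexa-1,5-diene | BrC(Br)=CC(C)(C)CC=C | intermediate
3 | lithium 3,3-dimethylhex-5-en-1-yn-1-ide (formed in the flask) | [Li]C#CC(C)(C)CC=C | intermediate
4 | 4,4-dimethylhept-1-en-5-yne | CC#CC(C)(C)CC=C | intermediate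
5 | 9-(4,4-dimethylhept-5-yn-1-yl)-9-borabicyclo[3.3.1]nonane (formed in the flask) | CC#CC(C)(C)CCCB1C2CCCC1CCC2 | intermediate
6 | 4,4-dimethylhept-5-yn-1-ol | CC#CC(C)(C)CCCO | intermediate
7 | 4,4-dimethylhept-5-ynal | CC#CC(C)(C)CCC=O | intermediate
8 | tert-butyldiphenyl(prop-2-yn-1-yloxy)silane | C#CCO[Si](c1ccccc1)(c1ccccc1)C(C)(C)C | starting material
9 | [3-(TBDPS-oxy)prop-1-yn-1-yl]lithium (formed in the flask) | [Li]C#CCO[Si](c1ccccc1)(c1ccccc1)C(C)(C)C | intermediate
10 | methyl 4-(TBDPS-oxy)but-2-ynoate | COC(=O)C#CCO[Si](c1ccccc1)(c1ccccc1)C(C)(C)C | intermediate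
11 | but-3-en-1-ylmagnesium bromide | C=CCC[Mg]Br | starting material
12 | methyl (2Z)-3-[(TBDPS-oxy)methyl]hepta-2,6-dienoate | C=CCC/C(=C/C(=O)OC)CO[Si](c1ccccc1)(c1ccccc1)C(C)(C)C | intermediate
13 | methacrolein (2-methylprop-2-enal) | CC(=C)C=O | starting material
14 | methyl (2Z,6E)-3-[(TBDPS-oxy)methyl]-7-methyl-8-oxoocta-2,6-dienoate | O=C/C(C)=C/CC/C(=C/C(=O)OC)CO[Si](c1ccccc1)(c1ccccc1)C(C)(C)C | intermediate
15 | methyl (2Z,6E)-3-[(TBDPS-oxy)methyl]-7-methylnona-2,6,8-trienoate | C=C/C(C)=C/CC/C(=C/C(=O)OC)CO[Si](c1ccccc1)(c1ccccc1)C(C)(C)C | intermediate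
16 | (2Z,6E)-3-[(TBDPS-oxy)methyl]-7-methylnona-2,6,8-trien-1-ol | C=C/C(C)=C/CC/C(=C/CO)CO[Si](c1ccccc1)(c1ccccc1)C(C)(C)C | intermediate
17 | (2Z,6E)-1-bromo-3-[(TBDPS-oxy)methyl]-7-methylnona-2,6,8-triene | C=C/C(C)=C/CC/C(=C/CBr)CO[Si](c1ccccc1)(c1ccccc1)C(C)(C)C | intermediate
18 | 2,2-dimethyl-1,3-dioxan-5-one | CC1(C)OCC(=O)CO1 | starting material
19 | SAMP, (S)-1-amino-2-(methoxymethyl)pyrrolidine | COC[C@@H]1CCCN1N | starting material
20 | (S)-N-(2,2-dimethyl-1,3-dioxan-5-ylidene)-2-(methoxymethyl)pyrrolidin-1-amine | COC[C@@H]1CCCN1N=C1COC(C)(C)OC1 | intermediate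
21 | lithium azaenolate of 20 (formed in the flask) | COC[C@@H]1CCCN1N([Li])C1=COC(C)(C)OC1 | intermediate
22 | SAMP hydrazone of (4S)-4-[(2Z,6E)-3-[(TBDPS-oxy)methyl]-7-methylnona-2,6,8-trien-1-yl]-2,2-dimethyl-1,3-dioxan-5-one | C=C/C(C)=C/CC/C(=C/C[C@@H]1OC(C)(C)OCC1=NN1CCC[C@H]1COC)CO[Si](c2ccccc2)(c2ccccc2)C(C)(C)C | intermediate
23 | (4S)-4-[(2Z,6E)-3-[(TBDPS-oxy)methyl]-7-methylnona-2,6,8-trien-1-yl]-2,2-dimethyl-1,3-dioxan-5-one | C=C/C(C)=C/CC/C(=C/C[C@@H]1OC(C)(C)OCC1=O)CO[Si](c2ccccc2)(c2ccccc2)C(C)(C)C | intermediate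
24 | (3S,5Z,9E)-1,3-dihydroxy-6-[(TBDPS-oxy)methyl]-10-methyldodeca-5,9,11-trien-2-one | C=C/C(C)=C/CC/C(=C/C[C@H](O)C(=O)CO)CO[Si](c1ccccc1)(c1ccccc1)C(C)(C)C | intermediate
25 | (3S,5Z,9E)-3-hydroxy-1-(TBDPS-oxy)-6-[(TBDPS-oxy)methyl]-10-methyldodeca-5,9,11-trien-2-one | C=C/C(C)=C/CC/C(=C/C[C@H](O)C(=O)CO[Si](c1ccccc1)(c1ccccc1)C(C)(C)C)CO[Si](c1ccccc1)(c1ccccc1)C(C)(C)C | intermediate
26 | (triphenylphosphoranylidene)ketene (Bestmann ylide) | O=C=C=P(c1ccccc1)(c1ccccc1)c1ccccc1 | starting material
27 | 3-O-[(triphenylphosphoranylidene)acetyl] ester of 25 (formed in the flask) | C=C/C(C)=C/CC/C(=C/C[C@H](OC(=O)C=P(c1ccccc1)(c1ccccc1)c1ccccc1)C(=O)CO[Si](c1ccccc1)(c1ccccc1)C(C)(C)C)CO[Si](c1ccccc1)(c1ccccc1)C(C)(C)C | intermediate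
28 | (5S)-4-[(TBDPS-oxy)methyl]-5-[(2Z,6E)-3-[(TBDPS-oxy)methyl]-7-methylnona-2,6,8-trien-1-yl]furan-2(5H)-one | C=C/C(C)=C/CC/C(=C/C[C@@H]1OC(=O)C=C1CO[Si](c2ccccc2)(c2ccccc2)C(C)(C)C)CO[Si](c2ccccc2)(c2ccccc2)C(C)(C)C | intermediate
29 | B-alkyl-9-BBN from 28, boron on the terminal carbon of the former vinyl group (formed in the flask) | C12CCCC(CCC1)B2CC/C(C)=C/CC/C(=C/C[C@@H]1OC(=O)C=C1CO[Si](c2ccccc2)(c2ccccc2)C(C)(C)C)CO[Si](c2ccccc2)(c2ccccc2)C(C)(C)C | intermediate
30 | (5S)-4-[(TBDPS-oxy)methyl]-5-[(2Z,6E)-9-(3-hydroxy-2,6,6-trimethylcyclohex-1-en-1-yl)-3-[(TBDPS-oxy)methyl]-7-methylnona-2,6-dien-1-yl]furan-2(5H)-one, both epimers at the ring-A carbinol | CC1=C(CC/C(C)=C/CC/C(=C/C[C@@H]2OC(=O)C=C2CO[Si](c3ccccc3)(c3ccccc3)C(C)(C)C)CO[Si](c3ccccc3)(c3ccccc3)C(C)(C)C)C(C)(C)CCC1O | intermediate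
31 | (5S)-4-[(TBDPS-oxy)methyl]-5-[(2Z,6E)-3-[(TBDPS-oxy)methyl]-7-methyl-9-(2,6,6-trimethyl-3-oxocyclohex-1-en-1-yl)nona-2,6-dien-1-yl]furan-2(5H)-one | CC1=C(CC/C(C)=C/CC/C(=C/C[C@@H]2OC(=O)C=C2CO[Si](c3ccccc3)(c3ccccc3)C(C)(C)C)CO[Si](c3ccccc3)(c3ccccc3)C(C)(C)C)C(C)(C)CCC1=O | intermediate
32 | (5S)-4-[(TBDPS-oxy)methyl]-5-[(2Z,6E)-9-[(3S)-3-hydroxy-2,6,6-trimethylcyclohex-1-en-1-yl]-3-[(TBDPS-oxy)methyl]-7-methylnona-2,6-dien-1-yl]furan-2(5H)-one | CC1=C(CC/C(C)=C/CC/C(=C/C[C@@H]2OC(=O)C=C2CO[Si](c3ccccc3)(c3ccccc3)C(C)(C)C)CO[Si](c3ccccc3)(c3ccccc3)C(C)(C)C)C(C)(C)CC[C@@H]1O | intermediate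
33 | (5S)-4-(hydroxymethyl)-5-[(2Z,6E)-3-(hydroxymethyl)-9-[(3S)-3-hydroxy-2,6,6-trimethylcyclohex-1-en-1-yl]-7-methylnona-2,6-dien-1-yl]furan-2(5H)-one (CNP0330392.1) | CC1=C(CC/C(C)=C/CC/C(=C/C[C@@H]2OC(=O)C=C2CO)CO)C(C)(C)CC[C@@H]1O | target

**Step count and risks**

Total step count: 20. Longest linear sequence: 15 steps (steps 5–10, 12–16 and 17–20, starting from 8).

Step 17 (proposed method). The alkyl group may fail to transfer from boron to the alkenylpalladium intermediate, so that the borane instead reduces the aldehyde by hydride transfer or the cyclised intermediate is simply protonated; 5-exo closure is a further possible leak. The fallback is known chemistry, a B-alkyl Suzuki–Miyaura coupling onto a preformed ring A; it sets out from 28 (through its borane 29) and comes back at 30. Commercial 2,6,6-trimethylcyclohex-2-en-1-one is epoxidised (H2O2, NaOH, MeOH) to 1,3,3-trimethyl-7-oxabicyclo[4.1.0]heptan-2-one F1. The epoxide is opened reductively at the α-carbon (PhSeSePh, NaBH4, AcOH, EtOH) to 3-hydroxy-2,6,6-trimethylcyclohexan-1-one F2, which is silylated (Et3SiCl, imidazole) to 2,6,6-trimethyl-3-(triethylsilyloxy)cyclohexan-1-one F3. Enolisation toward the only enolisable α-carbon and triflation (KN(SiMe3)2, PhNTf2, THF, −78 °C) should give 2,6,6-trimethyl-3-(triethylsilyloxy)cyclohex-1-en-1-yl trifluoromethanesulfonate F4. Coupling of 29 with F4 (Pd(dppf)Cl2, AsPh3, aq. K3PO4, DMF, rt) should give the ring-A triethylsilyl ether of 30 F5, and PPTS in MeOH should then free the carbinol to 30.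

Step 16. The intramolecular Wittig closure at the hindered, doubly oxygenated ketone may be slow, and prolonged heating may erode the adjacent carbinol centre by enolisation. The fallback sets out from 25 and comes back at 28: esterification with diethylphosphonoacetic acid (EDC·HCl, DMAP, CH2Cl2) should give the 3-O-(diethylphosphonoacetyl) ester of 25 F6, and an intramolecular Horner–Wadsworth–Emmons reaction under Masamune–Roush conditions (LiCl, i-Pr2NEt, MeCN, rt) should close the butenolide.

Step 6. The alkenylcopper adduct may equilibrate through its allenoate form before protonation, which would erode the alkene geometry. The fallback sets out from 11 and comes back at 12. Copper-catalysed anti-carbomagnesiation of prop-2-yn-1-ol with 11 (CuI cat., THF), quenched with I2, should give (2Z)-2-(but-3-en-1-yl)-3-iodoprop-2-en-1-ol F7, the magnesium alkoxide chelate fixing the anti addition. Silylation (t-BuPh2SiCl, imidazole) should give its TBDPS ether F8, and palladium-catalysed methoxycarbonylation (Pd(PPh3)2Cl2, CO, MeOH, Et3N) proceeds with retention of alkene geometry to 12.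

Further compounds
F1 | step 17 | 1,3,3-trimethyl-7-oxabicyclo[4.1.0]heptan-2-one (racemic) | CC12OC1CCC(C)(C)C2=O
F2 | step 17 | 3-hydroxy-2,6,6-trimethylcyclohexan-1-one | CC1C(O)CCC(C)(C)C1=O
F3 | step 17 | 2,6,6-trimethyl-3-(triethylsilyloxy)cyclohexan-1-one | CC1C(O[Si](CC)(CC)CC)CCC(C)(C)C1=O
F4 | step 17 | 2,6,6-trimethyl-3-(triethylsilyloxy)cyclohex-1-en-1-yl trifluoromethanesulfonate | CC1=C(OS(=O)(=O)C(F)(F)F)C(C)(C)CCC1O[Si](CC)(CC)CC
F5 | step 17 | ring-A triethylsilyl ether of 30 (both epimers) | CC1=C(CC/C(C)=C/CC/C(=C/C[C@@H]2OC(=O)C=C2CO[Si](c3ccccc3)(c3ccccc3)C(C)(C)C)CO[Si](c3ccccc3)(c3ccccc3)C(C)(C)C)C(C)(C)CCC1O[Si](CC)(CC)CC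
F6 | step 16 | 3-O-(diethylphosphonoacetyl) ester of 25 | C=C/C(C)=C/CC/C(=C/C[C@H](OC(=O)CP(=O)(OCC)OCC)C(=O)CO[Si](c1ccccc1)(c1ccccc1)C(C)(C)C)CO[Si](c1ccccc1)(c1ccccc1)C(C)(C)C
F7 | step 6 | (2Z)-2-(but-3-en-1-yl)-3-iodoprop-2-en-1-ol | C=CCC/C(=C/I)CO
F8 | step 6 | TBDPS ether of F7 | C=CCC/C(=C/I)CO[Si](c1ccccc1)(c1ccccc1)C(C)(C)C
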